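## Retrosynthetic overview
1. Target ⇒ MOM hydrolysis and retro-aromatic Claisen (C5' back to O4') ⇒ an 8-C-prenyl-4'-O-prenyl flavone tris-MOM ether. The 1,1-dimethylallyl group travels as a plain O-prenyl ether until the last step.
2. Key disconnection: the O1–C2 bond of ring C ⇒ a 2'-hydroxychalcone. It is closed by a new sulfinylative oxa-Michael reaction that uses no oxidant able to attack the alkenes.
3. Chalcone ⇒ Claisen–Schmidt union of a ring A acetophenone and a ring B aldehyde. The acetophenone keeps free only the OH next to the C-prenyl group, which fixes the 8-prenyl (not 6-prenyl) pattern.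
4. Acetophenone ⇒ phloroacetophenone + prenyl bromide (C-prenylation, selective bis-MOM). Aldehyde ⇒ 2,4-dihydroxybenzaldehyde + prenyl bromide (one-pot 4-O-prenylation and 2-O-MOM).
5. Ring order: rings A and B are bought as arenes. Ring C is the only ring built (step 5).

Assumption: the target has no stereocentre and is achiral, so there is no enantiomer to select. The only lasting stereo-element on the route is the E alkene of the chalcone.

## Route

Step 1
Reactants: 1 2',4',6'-trihydroxyacetophenone (phloroacetophenone); 2 prenyl bromide (1-bromo-3-methylbut-2-ene)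
Product: 3 1-[2,4,6-trihydroxy-3-(3-methylbut-2-en-1-yl)phenyl]ethanone
Conditions: KOH (1.0 equiv), H2O, 0 °C to rt, 2 (1.0 equiv) added slowly, 4 h
Reagents that add atoms: none
Why: C-alkylation of an ambident phloroglucinol-type phenoxide (SN2), where water solvates the oxygens so the soft allylic bromide is attacked by carbon, C3 and C5 are equivalent so only one mono-C-prenyl isomer can form, and one equivalent of base and halide limits over-alkylation (expected 40–50 %, unreacted 1 recovered).

Step 2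
Reactants: 3 1-[2,4,6-trihydroxy-3-(3-methylbut-2-en-1-yl)phenyl]ethanone
Product: 4 1-[2-hydroxy-4,6-bis(methoxymethoxy)-3-(3-methylbut-2-en-1-yl)phenyl]ethanone
Conditions: MOMCl (2.2 equiv), K2CO3 (3 equiv), acetone, 0 °C to rt, 3 h
Reagents that add atoms: chloromethyl methyl ether (MOMCl), COCCl
Why: Williamson-type O-alkylation in which the non-chelated 4-OH reacts first and then the less hindered chelated OH (C6, next to H), so the OH that stays free lies between the acetyl and the prenyl group and later becomes O1 next to C8.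

Step 3
Reactants: 5 2,4-dihydroxybenzaldehyde; 2 prenyl bromide (1-bromo-3-methylbut-2-ene)
Product: 7 2-(methoxymethoxy)-4-[(3-methylbut-2-en-1-yl)oxy]benzaldehyde, via 4-O-prenyl ether 6 (not isolated)
Conditions: K2CO3 (1.1 equiv), 2 (1.0 equiv), acetone, rt to 40 °C, 12 h; then K2CO3 (2 equiv), MOMCl (1.5 equiv), reflux, 3 h
Reagents that add atoms: chloromethyl methyl ether (MOMCl), COCCl
Why: Two Williamson etherifications in one flask, where the more acidic, non-chelated 4-OH takes the prenyl group while the 2-OH is held by its hydrogen bond to the aldehyde, and extra base and MOMCl at reflux then cap the 2-OH in the same base and solvent.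

Step 4
Reactants: 4 1-[2-hydroxy-4,6-bis(methoxymethoxy)-3-(3-methylbut-2-en-1-yl)phenyl]ethanone; 7 2-(methoxymethoxy)-4-[(3-methylbut-2-en-1-yl)oxy]benzaldehyde
Product: 8 (E)-1-[2-hydroxy-4,6-bis(methoxymethoxy)-3-(3-methylbut-2-en-1-yl)phenyl]-3-{2-(methoxymethoxy)-4-[(3-methylbut-2-en-1-yl)oxy]phenyl}prop-2-en-1-one
Conditions: KOH (50 % aq, 10 equiv), EtOH, rt, 48 h; cold dilute citric acid to pH 5
Reagents that add atoms: none
Why: Claisen–Schmidt aldol condensation whose E1cB dehydration gives the E enone, with every phenol masked except the chelated 2'-OH so neither partner is deactivated as a polyanion, and with MOM acetals and both prenyl groups inert to hydroxide.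

Step 5
Reactants: 8 (E)-1-[2-hydroxy-4,6-bis(methoxymethoxy)-3-(3-methylbut-2-en-1-yl)phenyl]-3-{2-(methoxymethoxy)-4-[(3-methylbut-2-en-1-yl)oxy]phenyl}prop-2-en-1-one
Product: 10 5,7-bis(methoxymethoxy)-2-{2-(methoxymethoxy)-4-[(3-methylbut-2-en-1-yl)oxy]phenyl}-8-(3-methylbut-2-en-1-yl)-4H-chromen-4-one, via 3-(phenylsulfinyl)flavanone 9 (not isolated)
Conditions: KH (2.5 equiv), PhS(O)OMe (1.5 equiv), THF, 0 to 45 °C, 12 h; AcOH (3 equiv); then 65 °C, 2 h
Reagents that add atoms: none
Why: Proposed new method: sulfinylative oxa-Michael ring closure, in which the potassium 2'-phenoxide of 8 adds 6-endo to the enone β-carbon (the O1–C2 bond, helped by the twisted 2',6'-dioxygenated aroyl group), the otherwise unfavourable flavanone enolate is intercepted at C3 by methyl benzenesulfinate (COS(=O)c1ccccc1) and pulled forward as the stabilised β-ketosulfoxide anion of 9 while KH removes the methanol as in a Claisen-type condensation, and after buffering with AcOH the epimerisable C3 sulfoxide reaches the trans-2,3 isomer whose C2–H lies cis to sulfur and leaves by thermal syn-elimination to give the pyranone; the sulfur electrophile reacts only with carbanions, so the two prenyl C=C bonds, the allyl aryl ether and the MOM acetals, which I2/DMSO, DDQ, SeO2 or divalent palladium would attack (the free 2'-OH sits ortho to the prenyl group), are untouched, and only the 8-prenyl isomer can form because no other OH is free; the closest known reaction types are the base-mediated chalcone–flavanone oxa-Michael equilibrium, the one-pot KH/sulfinate ester dehydrogenation of ketones and the thermal loss of sulfenic acid from 3-sulfinylchromanones.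

Step 6
Reactants: 10 5,7-bis(methoxymethoxy)-2-{2-(methoxymethoxy)-4-[(3-methylbut-2-en-1-yl)oxy]phenyl}-8-(3-methylbut-2-en-1-yl)-4H-chromen-4-one
Product: 12 2-[2,4-dihydroxy-5-(2-methylbut-3-en-2-yl)phenyl]-5,7-dihydroxy-8-(3-methylbut-2-en-1-yl)-4H-chromen-4-one (target), via rearranged 4'-phenol 11 (not isolated)
Conditions: EtOH–H2O 4:1, 130 °C, sealed tube, 36 h; cool; conc. HCl to 1 M, 50 °C, 3 h
Reagents that add atoms: none
Why: Water-accelerated aromatic Claisen rearrangement ([3,3]) moves the O-prenyl group with allylic inversion, as a 1,1-dimethylallyl group, to the less hindered ortho carbon C5' (C3' lies between two oxygens and the para carbon C1' is blocked, so no Cope relay), as is known for 2-alkoxy-4-prenyloxyaryl enones, and dilute HCl then hydrolyses the three MOM acetals under conditions that o-prenylphenols normally survive; no stereocentre is created.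

## Compound list
1 | 2',4',6'-trihydroxyacetophenone (phloroacetophenone) | CC(=O)c1c(O)cc(O)cc1O | starting material
2 | prenyl bromide (1-bromo-3-methylbut-2-ene) | CC(C)=CCBr | starting material
3 | 1-[2,4,6-trihydroxy-3-(3-methylbut-2-en-1-yl)phenyl]ethanone | CC(=O)c1c(O)cc(O)c(CC=C(C)C)c1O | intermediate
4 | 1-[2-hydroxy-4,6-bis(methoxymethoxy)-3-(3-methylbut-2-en-1-yl)phenyl]ethanone | CC(=O)c1c(OCOC)cc(OCOC)c(CC=C(C)C)c1O | intermediate
5 | 2,4-dihydroxybenzaldehyde | O=Cc1ccc(O)cc1O | starting material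
6 | 2-hydroxy-4-[(3-methylbut-2-en-1-yl)oxy]benzaldehyde | O=Cc1ccc(OCC=C(C)C)cc1O | intermediate
7 | 2-(methoxymethoxy)-4-[(3-methylbut-2-en-1-yl)oxy]benzaldehyde | O=Cc1ccc(OCC=C(C)C)cc1OCOC | intermediate
8 | (E)-1-[2-hydroxy-4,6-bis(methoxymethoxy)-3-(3-methylbut-2-en-1-yl)phenyl]-3-{2-(methoxymethoxy)-4-[(3-methylbut-2-en-1-yl)oxy]phenyl}prop-2-en-1-one | O=C(/C=C/c1ccc(OCC=C(C)C)cc1OCOC)c1c(OCOC)cc(OCOC)c(CC=C(C)C)c1O | intermediate
9 | 5,7-bis(methoxymethoxy)-2-{2-(methoxymethoxy)-4-[(3-methylbut-2-en-1-yl)oxy]phenyl}-8-(3-methylbut-2-en-1-yl)-3-(phenylsulfinyl)chroman-4-one (racemic mixture of diastereomers, all stereo-elements erased in the elimination) | O=C1C(S(=O)c2ccccc2)C(c2ccc(OCC=C(C)C)cc2OCOC)Oc2c(CC=C(C)C)c(OCOC)cc(OCOC)c12 | intermediate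
10 | 5,7-bis(methoxymethoxy)-2-{2-(methoxymethoxy)-4-[(3-methylbut-2-en-1-yl)oxy]phenyl}-8-(3-methylbut-2-en-1-yl)-4H-chromen-4-one | O=c1cc(-c2ccc(OCC=C(C)C)cc2OCOC)oc2c(CC=C(C)C)c(OCOC)cc(OCOC)c12 | intermediate
11 | 2-[4-hydroxy-2-(methoxymethoxy)-5-(2-methylbut-3-en-2-yl)phenyl]-5,7-bis(methoxymethoxy)-8-(3-methylbut-2-en-1-yl)-4H-chromen-4-one | O=c1cc(-c2cc(C(C)(C)C=C)c(O)cc2OCOC)oc2c(CC=C(C)C)c(OCOC)cc(OCOC)c12 | intermediate
12 | 2-[2,4-dihydroxy-5-(2-methylbut-3-en-2-yl)phenyl]-5,7-dihydroxy-8-(3-methylbut-2-en-1-yl)-4H-chromen-4-one (achiral) | C=CC(C)(C)c1cc(-c2cc(=O)c3c(O)cc(O)c(CC=C(C)C)c3o2)c(O)cc1O | target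

## Step count
Total step count: 6.
Longest linear sequence: 5 (steps 1, 2, 4, 5, 6).

## Steps most likely to fail

**1. Step 5 (the proposed new step).**
- Risk: the flavanone enolate is present only in a very small equilibrium amount beside the phenoxide, so its capture may be slow.
- Risk: the phenoxide may be O-sulfinylated reversibly.
- Fallback (known chemistry; sets out from 4, uses 7, bypasses 8, comes back at 9 and so at 10): the C–S bond is made before the C=C bond.
  - Ordinary enolate sulfinylation of 4 (KH, PhS(O)OMe, THF) gives 1-[2-hydroxy-4,6-bis(methoxymethoxy)-3-(3-methylbut-2-en-1-yl)phenyl]-2-(phenylsulfinyl)ethanone F1.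
  - F1 and 7 with catalytic piperidine/AcOH in toluene at 90 °C undergo Knoevenagel condensation to the α-(phenylsulfinyl)chalcone F2.
  - The doubly activated double bond of F2 takes up the phenol to give 9, which loses sulfenic acid in the same pot to give 10.

**2. Step 6.**
- Risk: some migration to C3', or thermal damage to an advanced intermediate.
- Risk: acid-induced closure of the o-prenylphenols to a chroman or a dihydrobenzofuran.
- Fallback (sets out from 7, uses 4, comes back at 12): the sigmatropic shift is moved to the simple aldehyde.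
  - Heating 7 in N,N-diethylaniline at 190 °C gives 4-hydroxy-2-(methoxymethoxy)-5-(2-methylbut-3-en-2-yl)benzaldehyde F3, from which any C3 isomer is easily removed.
  - MOMCl/K2CO3 gives 2,4-bis(methoxymethoxy)-5-(2-methylbut-3-en-2-yl)benzaldehyde F4.
  - Condensation with 4 as in step 4 gives the tetra-MOM chalcone F5.
  - Ring closure as in step 5 runs through the tetra-MOM 3-(phenylsulfinyl)flavanone F6 to the tetra-MOM flavone F7.
  - A short hydrolysis (HCl, MeOH, rt to 40 °C) gives 12 without heating a late intermediate.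

**3. Step 1.**
- Risk: modest yield through O-prenylation and di- or gem-diprenylation.
- Fallback (sets out from 1, comes back at 3): an O-to-C relay replaces direct C-alkylation.
  - The non-chelated 4-OH of 1 is etherified with 3-chloro-3-methylbut-1-yne (CuCl2 1 mol %, DBU, MeCN, 0 °C) to give 1-{2,6-dihydroxy-4-[(2-methylbut-3-yn-2-yl)oxy]phenyl}ethanone F8.
  - Semihydrogenation (H2, Pd on CaCO3 poisoned with Pb(OAc)2, quinoline, EtOAc) gives 1-{2,6-dihydroxy-4-[(2-methylbut-3-en-2-yl)oxy]phenyl}ethanone F9.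
  - Aromatic Claisen rearrangement in toluene at 110 °C delivers a linear prenyl group to either of the two equivalent ortho carbons, giving 3 as the only isomer.

## Further compounds
F1 | step 5 | 1-[2-hydroxy-4,6-bis(methoxymethoxy)-3-(3-methylbut-2-en-1-yl)phenyl]-2-(phenylsulfinyl)ethanone | O=C(CS(=O)c1ccccc1)c1c(OCOC)cc(OCOC)c(CC=C(C)C)c1O
F2 | step 5 | 1-[2-hydroxy-4,6-bis(methoxymethoxy)-3-(3-methylbut-2-en-1-yl)phenyl]-3-{2-(methoxymethoxy)-4-[(3-methylbut-2-en-1-yl)oxy]phenyl}-2-(phenylsulfinyl)prop-2-en-1-one (E/Z mixture) | O=C(C(=Cc1ccc(OCC=C(C)C)cc1OCOC)S(=O)c1ccccc1)c1c(OCOC)cc(OCOC)c(CC=C(C)C)c1O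
F3 | step 6 | 4-hydroxy-2-(methoxymethoxy)-5-(2-methylbut-3-en-2-yl)benzaldehyde | O=Cc1cc(C(C)(C)C=C)c(O)cc1OCOC
F4 | step 6 | 2,4-bis(methoxymethoxy)-5-(2-methylbut-3-en-2-yl)benzaldehyde | O=Cc1cc(C(C)(C)C=C)c(OCOC)cc1OCOC
F5 | step 6 | (E)-3-[2,4-bis(methoxymethoxy)-5-(2-methylbut-3-en-2-yl)phenyl]-1-[2-hydroxy-4,6-bis(methoxymethoxy)-3-(3-methylbut-2-en-1-yl)phenyl]prop-2-en-1-one | O=C(/C=C/c1cc(C(C)(C)C=C)c(OCOC)cc1OCOC)c1c(OCOC)cc(OCOC)c(CC=C(C)C)c1O
F6 | step 6 | 2-[2,4-bis(methoxymethoxy)-5-(2-methylbut-3-en-2-yl)phenyl]-5,7-bis(methoxymethoxy)-8-(3-methylbut-2-en-1-yl)-3-(phenylsulfinyl)chroman-4-one (racemic mixture of diastereomers) | O=C1C(S(=O)c2ccccc2)C(c2cc(C(C)(C)C=C)c(OCOC)cc2OCOC)Oc2c(CC=C(C)C)c(OCOC)cc(OCOC)c12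
F7 | step 6 | 2-[2,4-bis(methoxymethoxy)-5-(2-methylbut-3-en-2-yl)phenyl]-5,7-bis(methoxymethoxy)-8-(3-methylbut-2-en-1-yl)-4H-chromen-4-one | O=c1cc(-c2cc(C(C)(C)C=C)c(OCOC)cc2OCOC)oc2c(CC=C(C)C)c(OCOC)cc(OCOC)c12
F8 | step 1 | 1-{2,6-dihydroxy-4-[(2-methylbut-3-yn-2-yl)oxy]phenyl}ethanone | CC(=O)c1c(O)cc(OC(C)(C)C#C)cc1O
F9 | step 1 | 1-{2,6-dihydroxy-4-[(2-methylbut-3-en-2-yl)oxy]phenyl}ethanone | CC(=O)c1c(O)cc(OC(C)(C)C=C)cc1O
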